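The partner charge and its feed stay the same through the earlier runs, 1.2 equiv over 20 min, so hold the substrate's clock against that feed.

| flask | substrate | partner | reagent | temperature | remark | time |
|---|---|---|---|---|---|---|
| noon | 0.27 M | 1.2 equiv (fed, over 20 min) | 1.3 equiv | 0 °C | run made earlier |  |
| winter | 0.60 M | 1.2 equiv (fed, over 20 min) | 1.3 equiv | 11 °C | run made earlier |  |
| spring | 0.40 M | 1.2 equiv (fed, over 20 min) | 2.6 equiv | 0 °C | run made earlier |  |
| violet | 0.40 M | 1.20 equiv | 1.30 equiv | 5 °C | everything together at the start | 30 min |
| ochre | 0.40 M | 1.20 equiv (fed, over 20 min) | 1.30 equiv | 5 °C |  | 30 min |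

- noon (time / min: target / %, substrate / %): 6.00: 0, 78.6; 12.0: 2.2, 62.9; 20.0: 7.1, 50.8; 25.0: 9.5, 45.6; 30.0: 11.3, 43.9
- winter (time / min: target / %, substrate / %): 6.00: 4.1, 27.5; 12.0: 10.2, 15.1; 20.0: 13.9, 12.6; 25.0: 14.2, 11.9; 30.0: 13.6, 12.1
- spring (time / min: target / %, substrate / %): 6.00: 2.2, 49.1; 12.0: 8.5, 28.3; 20.0: 17.3, 16.6; 25.0: 21.9, 13.3; 30.0: 23.4, 11.1

(each reading ± 0.5 percentage points)



1. which of the two ends with the higher amount of target, in percent of the substrate charged ("neither" if they lie within 2 percentage points) (violet / ochre / neither)
2. target at the end, in percent of the substrate charged, violet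
3. target at the end, in percent of the substrate charged, ochre

Take the logarithm of the first substrate reading and divide by time and reagent concentration. Spring gives the reading k = 0.114 /M/min and noon gives 0.114 /M/min, so the early loss reads as first order in reagent. Winter reads 0.276 /M/min. Interpolate ln k in temperature between spring and winter to get 0.170 /M/min at 5 °C.

Now multiply by charged reagent c_B and feed time t_f. This gives N = k c_B t_f = 1.77 for ochre, the feed number: the substrate lifetimes that pass during the feed, pseudo-first-order with reagent held at charge. This reckons 17.0% of the substrate left when ochre's partner is just fully in, while violet has its partner in from the start. Expect violet ahead.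

Test it on the runs: N is 0.803 at noon, 2.37 in spring and 4.30 in winter, with target read at 11.3%, 23.4% and 13.6% after 30.0 min. Spring, with 2.6 equiv of reagent, reads higher than noon and winter, though its N lies between theirs, so target doesn't rise in step with N. Commit to the direction. Ochre has the reagent charge of noon and winter and an N between theirs, so put it near their values.

The forecast says violet, with 20% for violet and 15% for ochre, since in violet “partner is present early and catches the intermediate before it is lost”.

The flasks give 21.1% in violet and 14.8% in ochre, so violet leads, and ochre ends above noon's and winter's values.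

    open intermediate + second intermediate → target (k = 1.42 /M/min, Ea = 41.0 kJ/mol)
    substrate + open intermediate → side product (k = 0.524 /M/min, Ea = 42.0 kJ/mol)
    2 open intermediate → homo product (k = 2.81 /M/min, Ea = 50.0 kJ/mol)
    reagent + partner → second intermediate (k = 0.373 /M/min, Ea = 60.0 kJ/mol)
    substrate + reagent → open intermediate (k = 0.182 /M/min, Ea = 69.0 kJ/mol)
    (constants at 5 °C)

In violet, half of the turnover of substrate with reagent up to the end was done by 3.67 min and half of that of the target step by 7.55 min, and partner still stood at 35.7% of its charge after 15.0 min. In ochre, at the end of the feed, substrate stood at 29.0% against the reckoned 17.0%, with target at 11.6% and homo product at 25.8% (counted as the two it holds).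

Carry N to violet stopped at 8.0 min, putting that time in place of the feed: N becomes 0.709, which reckons 49.2% of the substrate left. That flask holds 61.3% of substrate, with target at 11.1%.

All runs were computed for substances that don't exist.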